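**Plan**
Atom labels: dihydrofuran ring A (O1, C2, C3) is fused to benzene ring B (C3a–C7a; C5 carries ring C, C6 carries OH); dihydrofuran ring C (O1', C2', C3') is fused to benzene ring D (4'-OH, 6'-styryl).
Cuts, in retrosynthetic order: the ten O–benzyl bonds; the aryl–vinyl bond at C6' (Heck); C2'–C3' of ring C (carbene C–H insertion) and the O1'–ring D bond (SNAr); the C5–C2' bond (carbonylation of a C5 triflate); last O1–C2 and C3a–C3 of ring A, which leaves 2-benzyloxy-1,4-benzoquinone and perbenzylated oxyresveratrol.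
The last cut is possible because ring B is a resorcinol with O1 para to C5 and the C6 oxygen next to C5, i.e. a 2-alkoxy-1,4-benzoquinone: quinone C4=O becomes O1, quinone C5 becomes C3a, the 2-alkoxy group becomes the C6 oxygen, and the quinone C1 oxygen ends on C5 as a phenol the target lacks. This extra oxygen activates the quinone and is then removed as the triflate through which the carbon bearing ring C is attached.
The 2,4-dioxygenated aryl group on C2 polarises the stilbene, so C3 is the nucleophilic and C2 the cationic carbon.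
Forward: rings A/B from quinone plus stilbene, then C5 triflate, ester, CH2OH, ether to the ring D nitrile, hydrazone, ring C by C–H insertion, C2' epimerisation, Heck, debenzylation.
Stereochemistry: C3 from a chiral titanium diolate (reagent control), C2 trans by reversible closure; C3' from a chiral dirhodium carboxylate, C2' trans by acid equilibration; E alkene from the Heck reaction.

Key step: step 3

The sense of induction of the diol on titanium (step 3) and of Rh2(PTAD)4 (step 10) is to be established on the first run.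
Abbreviation: "DBF" is the (2R,3R)-6-(benzyloxy)-2-[2,4-bis(benzyloxy)phenyl]-3-[3,5-bis(benzyloxy)phenyl]-2,3-dihydro-1-benzofuran skeleton of compound 5, substituted at C5.

**Step 1**
Reactants: 1 oxyresveratrol
Product: 2 (E)-tetra-O-benzyloxyresveratrol
Conditions: BnBr, K2CO3, DMF, 60 °C
Reagents that add atoms: benzyl bromide, BrCc1ccccc1
Why: Fourfold Williamson etherification of the phenols should give the tetrabenzyl ether, a protecting group that survives every later step and is removed in one operation at the end.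

**Step 2**
Reactants: 3 3-(benzyloxy)phenol
Product: 4 2-(benzyloxy)-1,4-benzoquinone
Conditions: (KSO3)2NO (2.2 equiv), KH2PO4, H2O–acetone, 0 °C → rt
Reagents that add atoms: potassium nitrosodisulfonate, [K+].[K+].[O]N(S(=O)(=O)[O-])S(=O)(=O)[O-]
Why: Oxidation of a para-unsubstituted phenol by the nitroxyl radical salt (Teuber oxidation) should give the para-quinone, and since the free para position is ortho to the benzyloxy group the product is the 2-alkoxy-1,4-quinone.

**Step 3**
Reactants: 4 2-(benzyloxy)-1,4-benzoquinone; 2 (E)-tetra-O-benzyloxyresveratrol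
Product: 5 DBF-5-ol, (2R,3R)-trans
Conditions: TiCl4/Ti(OiPr)4 (1:1), trans-2,2-dimethyl-α,α,α',α'-tetraphenyl-1,3-dioxolane-4,5-dimethanol (1.1 equiv per Ti; whichever enantiomer gives (2R,3R)-5), CH2Cl2, −78 → −40 °C; then H2O
Reagents that add atoms: none
Why: The chiral titanium diolate dichloride, a tetravalent titanium Lewis acid, chelates quinone 4 through the C1 carbonyl oxygen and the C2 benzyloxy oxygen, which makes quinone C5 the electrophilic carbon; the alkene carbon of 2 that carries the 3,5-bis(benzyloxy)phenyl group attacks it, and the positive charge develops on the other alkene carbon, where the 2,4-bis(benzyloxy)phenyl ring stabilises it as a quinone-methide-like oxocarbenium ion. The oxygen on quinone C4 then closes dihydrofuran ring A onto this cation (5-exo-trig, O1–C2 bond) and tautomerisation aromatises ring B, so the net result is a formal [3+2] cycloaddition that forms C3a–C3 and O1–C2 in one operation and leaves the former C1 carbonyl as the C5 phenol. The closest known reaction type is the titanium-promoted formal [3+2] cycloaddition of 2-alkoxy-1,4-benzoquinones with (E)-1-arylpropenes, which has an enantioselective form with tartrate-derived diol ligands; here a 1,2-diarylethene takes the place of the arylpropene. C3 is set in the C–C bond-forming step by the face of the alkene that can reach the ligand-shielded quinone (reagent control), and C2 follows from C3 because ring closure, reversible through the stabilised cation, ends at the trans-2,3-diaryl arrangement (thermodynamic control). The step needs regioselectivity on both partners and chemoselectivity for the alkene over Friedel–Crafts attack by the resorcinol diether ring: chelation of the 2-alkoxyquinone directs attack to C5, the one-sided donor substitution of the stilbene fixes which alkene carbon is nucleophilic, and the enol-ether-like alkene is the most nucleophilic site of 2.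

**Step 4**
Reactants: 5 DBF-5-ol
Product: 6 DBF-5-yl trifluoromethanesulfonate
Conditions: Tf2O, pyridine, CH2Cl2, 0 °C
Reagents that add atoms: trifluoromethanesulfonic anhydride, O=S(=O)(OS(=O)(=O)C(F)(F)F)C(F)(F)F
Why: O-Sulfonylation of the phenol should turn the oxygen that served the cycloaddition into a leaving group for palladium without touching the benzyl ethers or the stereocenters.

**Step 5**
Reactants: 6 DBF-5-yl trifluoromethanesulfonate
Product: 7 methyl DBF-5-carboxylate
Conditions: Pd(OAc)2 (cat.), dppp, CO (1 atm), Et3N, MeOH–DMF, 70 °C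
Reagents that add atoms: carbon monoxide, [C-]#[O+]; methanol, CO
Why: Palladium-catalysed alkoxycarbonylation of an aryl triflate (oxidative addition of zerovalent palladium, CO insertion, methanolysis of the acyl complex) should replace the C5 oxygen by carbon, the bidentate phosphine compensating for the electron-rich ring.

**Step 6**
Reactants: 7 methyl DBF-5-carboxylate
Product: 8 DBF-5-ylmethanol
Conditions: LiAlH4, THF, 0 °C; then H2O
Reagents that add atoms: none
Why: Hydride reduction of the ester should give the primary benzylic alcohol, since benzyl ethers and the dihydrofuran ring are inert to LiAlH4.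

**Step 7**
Reactants: 9 4-bromo-2,6-difluorobenzonitrile
Product: 10 2-(benzyloxy)-4-bromo-6-fluorobenzonitrile
Conditions: BnOH (1.0 equiv), NaH, THF, −20 → 0 °C
Reagents that add atoms: benzyl alcohol, OCc1ccccc1
Why: Nucleophilic aromatic substitution of one of the two equivalent fluorides ortho to the nitrile should stop at the mono-ether, because the first alkoxy group deactivates the ring and the bromide para to the nitrile is the poorer leaving group.

**Step 8**
Reactants: 8 DBF-5-ylmethanol; 10 2-(benzyloxy)-4-bromo-6-fluorobenzonitrile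
Product: 11 2-(benzyloxy)-4-bromo-6-(DBF-5-ylmethoxy)benzonitrile
Conditions: NaH, THF–DMF, 0 °C → rt
Reagents that add atoms: none
Why: A second SNAr at the remaining nitrile-activated fluoride by the sodium alkoxide of 8 should join the two halves under basic conditions that the acid-labile, electron-rich benzylic alcohol tolerates.

**Step 9**
Reactants: 11 2-(benzyloxy)-4-bromo-6-(DBF-5-ylmethoxy)benzonitrile; 12 1,3-bis(benzyloxy)-5-bromobenzene
Product: 15 N-unsubstituted hydrazone of the diaryl ketimine, via aryl Grignard reagent 13 (not isolated), via N–H ketimine 14 (not isolated)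
Conditions: 12, Mg, THF, rt; transfer onto 11, THF–toluene, 60 °C; MeOH, 0 °C; N2H4·H2O, AcOH (cat.), EtOH, 70 °C
Reagents that add atoms: hydrazine hydrate, NN.O
Why: Grignard addition to the nitrile (linear and reachable between its two ortho alkoxy groups, the aryl bromide being inert to ArMgBr) should give the N-magnesio ketimine, and after protonation transimination with hydrazine, which attacks the protonated N–H ketimine far more readily than it would a doubly ortho-substituted ketone, should give the hydrazone.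

**Step 10**
Reactants: 15 hydrazone
Product: 17 cis-dihydrobenzofuran (2'S,3'R) with ring C closed, via diaryldiazomethane 16 (not isolated)
Conditions: activated MnO2, CH2Cl2, 0 °C → rt, filter; Rh2(PTAD)4 (dirhodium tetrakis[(1-adamantyl)(phthalimido)acetate], 1 mol %; enantiomer as required for 17), CH2Cl2, 0 °C
Reagents that add atoms: none
Why: Dehydrogenation of the hydrazone gives the diaryldiazomethane, and the donor/donor carbene on divalent rhodium should insert into a C–H bond of the OCH2 group five atoms away (1,5-insertion with a hydride-transfer-like transition state), preferring the CH2 on the 2,4-dioxygenated ring B over the plain benzyl CH2 on electronic grounds, with C3' fixed by the chiral carboxylate ligands (catalyst control) and C2' placed cis by the insertion geometry.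

**Step 11**
Reactants: 17 cis-dihydrobenzofuran (2'S,3'R)
Product: 18 trans-dihydrobenzofuran (2'R,3'R), octabenzyl ether bromide
Conditions: CF3CO2H (cat.), CH2Cl2, 0 °C
Reagents that add atoms: none
Why: Acid-catalysed epimerisation through reversible ionisation of the C2'–O1' bond to a benzylic cation, stabilised by the ortho benzyloxy group and the para furan oxygen of ring B, should end at the thermodynamically preferred trans isomer with C3' untouched, while ring A can ionise in the same way but is already trans.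

**Step 12**
Reactants: 19 2,4-bis(benzyloxy)benzaldehyde
Product: 20 2,4-bis(benzyloxy)styrene
Conditions: Ph3PCH3Br, KOtBu, THF, 0 °C → rt
Reagents that add atoms: methyltriphenylphosphonium bromide, [Br-].C[P+](c1ccccc1)(c1ccccc1)c1ccccc1
Why: Wittig methylenation of the aldehyde with the non-stabilised ylide should give the terminal alkene.

**Step 13**
Reactants: 18 octabenzyl ether bromide; 20 2,4-bis(benzyloxy)styrene
Product: 21 deca-O-benzyl derivative of the target
Conditions: Pd(OAc)2 (cat.), P(o-tol)3, Et3N, DMF, 100 °C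
Reagents that add atoms: none
Why: Heck reaction (oxidative addition of zerovalent palladium into the unhindered aryl bromide, syn insertion at the terminal alkene carbon, syn β-hydride elimination) should give the E-stilbene.

**Step 14**
Reactants: 21 deca-O-benzyl derivative of the target
Product: 22 target
Conditions: BCl3, pentamethylbenzene, CH2Cl2, −78 °C; then MeOH, H2O
Reagents that add atoms: none
Why: Lewis-acid debenzylation, in which BCl3 activates each aryl benzyl ether and pentamethylbenzene traps the benzyl cation as a non-basic scavenger, should free all ten phenols at a temperature at which the stilbene and the benzylic C–O bonds of rings A and C do not ionise, so no stereocenter is touched.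

**Compound list**
1 | oxyresveratrol, (E)-4-[2-(3,5-dihydroxyphenyl)ethenyl]benzene-1,3-diol | Oc1ccc(/C=C/c2cc(O)cc(O)c2)c(O)c1 | starting material
2 | (E)-2,4-bis(benzyloxy)-1-{2-[3,5-bis(benzyloxy)phenyl]ethenyl}benzene | c1ccccc1COc1ccc(/C=C/c2cc(OCc3ccccc3)cc(OCc3ccccc3)c2)c(OCc2ccccc2)c1 | intermediate
3 | 3-(benzyloxy)phenol | Oc1cccc(OCc2ccccc2)c1 | starting material
4 | 2-(benzyloxy)cyclohexa-2,5-diene-1,4-dione | O=C1C=CC(=O)C(OCc2ccccc2)=C1 | intermediate
5 | (2R,3R)-6-(benzyloxy)-2-[2,4-bis(benzyloxy)phenyl]-3-[3,5-bis(benzyloxy)phenyl]-2,3-dihydro-1-benzofuran-5-ol | c1ccccc1COc1cc(OCc2ccccc2)cc([C@@H]2c3cc(O)c(OCc4ccccc4)cc3O[C@H]2c2ccc(OCc3ccccc3)cc2OCc2ccccc2)c1 | intermediate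
6 | 5-trifluoromethanesulfonate of 5 | c1ccccc1COc1cc(OCc2ccccc2)cc([C@@H]2c3cc(OS(=O)(=O)C(F)(F)F)c(OCc4ccccc4)cc3O[C@H]2c2ccc(OCc3ccccc3)cc2OCc2ccccc2)c1 | intermediate
7 | methyl (2R,3R)-6-(benzyloxy)-2-[2,4-bis(benzyloxy)phenyl]-3-[3,5-bis(benzyloxy)phenyl]-2,3-dihydro-1-benzofuran-5-carboxylate | c1ccccc1COc1cc(OCc2ccccc2)cc([C@@H]2c3cc(C(=O)OC)c(OCc4ccccc4)cc3O[C@H]2c2ccc(OCc3ccccc3)cc2OCc2ccccc2)c1 | intermediate
8 | [(2R,3R)-6-(benzyloxy)-2-[2,4-bis(benzyloxy)phenyl]-3-[3,5-bis(benzyloxy)phenyl]-2,3-dihydro-1-benzofuran-5-yl]methanol | c1ccccc1COc1cc(OCc2ccccc2)cc([C@@H]2c3cc(CO)c(OCc4ccccc4)cc3O[C@H]2c2ccc(OCc3ccccc3)cc2OCc2ccccc2)c1 | intermediate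
9 | 4-bromo-2,6-difluorobenzonitrile | N#Cc1c(F)cc(Br)cc1F | starting material
10 | 2-(benzyloxy)-4-bromo-6-fluorobenzonitrile | N#Cc1c(F)cc(Br)cc1OCc1ccccc1 | intermediate
11 | 2-(benzyloxy)-4-bromo-6-(DBF-5-ylmethoxy)benzonitrile | c1ccccc1COc1cc(OCc2ccccc2)cc([C@@H]2c3cc(COc4cc(Br)cc(OCc5ccccc5)c4C#N)c(OCc4ccccc4)cc3O[C@H]2c2ccc(OCc3ccccc3)cc2OCc2ccccc2)c1 | intermediate
12 | 1,3-bis(benzyloxy)-5-bromobenzene | Brc1cc(OCc2ccccc2)cc(OCc2ccccc2)c1 | starting material
13 | [3,5-bis(benzyloxy)phenyl]magnesium bromide | Br[Mg]c1cc(OCc2ccccc2)cc(OCc2ccccc2)c1 | intermediate (not isolated)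
14 | 1-[2-(benzyloxy)-4-bromo-6-(DBF-5-ylmethoxy)phenyl]-1-[3,5-bis(benzyloxy)phenyl]methanimine | c1ccccc1COc1cc(OCc2ccccc2)cc([C@@H]2c3cc(COc4cc(Br)cc(OCc5ccccc5)c4C(=N)c4cc(OCc5ccccc5)cc(OCc5ccccc5)c4)c(OCc4ccccc4)cc3O[C@H]2c2ccc(OCc3ccccc3)cc2OCc2ccccc2)c1 | intermediate (not isolated)
15 | hydrazone of 14 (C=N–NH2 in place of C=NH) | c1ccccc1COc1cc(OCc2ccccc2)cc([C@@H]2c3cc(COc4cc(Br)cc(OCc5ccccc5)c4C(=NN)c4cc(OCc5ccccc5)cc(OCc5ccccc5)c4)c(OCc4ccccc4)cc3O[C@H]2c2ccc(OCc3ccccc3)cc2OCc2ccccc2)c1 | intermediate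
16 | diaryldiazomethane from 15 (C=N2 in place of C=N–NH2) | c1ccccc1COc1cc(OCc2ccccc2)cc([C@@H]2c3cc(COc4cc(Br)cc(OCc5ccccc5)c4C(=[N+]=[N-])c4cc(OCc5ccccc5)cc(OCc5ccccc5)c4)c(OCc4ccccc4)cc3O[C@H]2c2ccc(OCc3ccccc3)cc2OCc2ccccc2)c1 | intermediate (not isolated)
17 | (2R,3R)-6-(benzyloxy)-5-[(2S,3R)-4-(benzyloxy)-3-[3,5-bis(benzyloxy)phenyl]-6-bromo-2,3-dihydro-1-benzofuran-2-yl]-2-[2,4-bis(benzyloxy)phenyl]-3-[3,5-bis(benzyloxy)phenyl]-2,3-dihydro-1-benzofuran (ring C cis) | c1ccccc1COc1cc(OCc2ccccc2)cc([C@@H]2c3cc([C@H]4Oc5cc(Br)cc(OCc6ccccc6)c5[C@H]4c4cc(OCc5ccccc5)cc(OCc5ccccc5)c4)c(OCc4ccccc4)cc3O[C@H]2c2ccc(OCc3ccccc3)cc2OCc2ccccc2)c1 | intermediate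
18 | the (2R,3R)/(2'R,3'R) isomer of 17 (ring C trans) | c1ccccc1COc1cc(OCc2ccccc2)cc([C@@H]2c3cc([C@@H]4Oc5cc(Br)cc(OCc6ccccc6)c5[C@H]4c4cc(OCc5ccccc5)cc(OCc5ccccc5)c4)c(OCc4ccccc4)cc3O[C@H]2c2ccc(OCc3ccccc3)cc2OCc2ccccc2)c1 | intermediate
19 | 2,4-bis(benzyloxy)benzaldehyde | O=Cc1ccc(OCc2ccccc2)cc1OCc1ccccc1 | starting material
20 | 2,4-bis(benzyloxy)-1-ethenylbenzene | C=Cc1ccc(OCc2ccccc2)cc1OCc1ccccc1 | intermediate
21 | deca-O-benzyl derivative of the target (18 with Br replaced by (E)-2-[2,4-bis(benzyloxy)phenyl]ethenyl) | c1ccccc1COc1cc(OCc2ccccc2)cc([C@@H]2c3cc([C@@H]4Oc5cc(/C=C/c6ccc(OCc7ccccc7)cc6OCc6ccccc6)cc(OCc6ccccc6)c5[C@H]4c4cc(OCc5ccccc5)cc(OCc5ccccc5)c4)c(OCc4ccccc4)cc3O[C@H]2c2ccc(OCc3ccccc3)cc2OCc2ccccc2)c1 | intermediate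
22 | target | Oc1cc(O)cc([C@@H]2c3cc([C@@H]4Oc5cc(/C=C/c6ccc(O)cc6O)cc(O)c5[C@H]4c4cc(O)cc(O)c4)c(O)cc3O[C@H]2c2ccc(O)cc2O)c1 | target

**Count**
Total steps: 14. Longest linear sequence: 11 steps (1, 3, 4, 5, 6, 8, 9, 10, 11, 13, 14).

**Steps most likely to fail**

Step 3. The facial selectivity of the C–C bond formation may be low, because the ligand environment was shaped for 1-arylpropenes and the alkene here carries a second aryl group at the attacking carbon. The fallback sets out from 2 and 4 and comes back at 5. The cycloaddition is run with the achiral promoter TiCl4/Ti(OiPr)4 (1:1, CH2Cl2, −78 °C) to give the racemic trans phenol F1. Acylation with (1S)-camphanic chloride (pyridine, DMAP, CH2Cl2) gives the (2R,3R) camphanate F2 and the (2S,3S) camphanate F3, which are separated by crystallisation or chromatography. LiOH in THF–H2O then cleaves F2 to 5.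

Step 9. Addition of the Grignard reagent to the nitrile between two alkoxy groups may stall, or be diverted into displacement of an ortho alkoxy group or into magnesium–bromine exchange. The fallback sets out from 8 and comes back at 15. Commercial 1-bromo-3,5-difluorobenzene is deprotonated between the fluorines (LiN(iPr)2, THF, −78 °C) and added to commercial 3,5-bis(benzyloxy)benzaldehyde to give the racemic carbinol F4. MnO2 oxidises it to the difluorobenzophenone F5. BnOH/NaH replaces one fluoride to give the monofluoro ketone F6, and the sodium alkoxide of 8 replaces the other to give the ketone ether F7. Condensation with N2H4·H2O (AcOH cat., n-BuOH, 110 °C) then gives 15.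

Step 14. The Lewis acid may ionise the electron-rich stilbene, or the benzylic C–O bonds next to it, while ten ethers are being cleaved, which would lead to cyclisation onto a resorcinol ring or to oligomerisation. The fallback sets out from 18 and comes back at 22. The eight benzyl groups of 18 are removed with BCl3/pentamethylbenzene (CH2Cl2, −78 °C) before any alkene is present, giving the octaphenol bromide F8. TBSCl/imidazole (DMF) gives the octakis(tert-butyldimethylsilyl) ether F9. Commercial 2,4-dihydroxybenzaldehyde is silylated to 2,4-bis(tert-butyldimethylsilyloxy)benzaldehyde F10 and methylenated (Ph3PCH3Br, KOtBu) to 2,4-bis(tert-butyldimethylsilyloxy)styrene F11. Heck coupling of F9 with F11 (Pd(OAc)2, P(o-tol)3, Et3N, DMF) gives the decakis-O-(tert-butyldimethylsilyl) derivative F12 of the target. Buffered fluoride (Bu4NF/AcOH, THF, 0 °C) then releases 22 without acid.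

**Further compounds**
F1 | step 3 | racemic trans-6-(benzyloxy)-2-[2,4-bis(benzyloxy)phenyl]-3-[3,5-bis(benzyloxy)phenyl]-2,3-dihydro-1-benzofuran-5-ol | c1ccccc1COc1cc(OCc2ccccc2)cc([C@@H]2c3cc(O)c(OCc4ccccc4)cc3O[C@H]2c2ccc(OCc3ccccc3)cc2OCc2ccccc2)c1.c1ccccc1COc1cc(OCc2ccccc2)cc([C@H]2c3cc(O)c(OCc4ccccc4)cc3O[C@@H]2c2ccc(OCc3ccccc3)cc2OCc2ccccc2)c1
F2 | step 3 | (1S,4R)-camphanate of (2R,3R)-5 | c1ccccc1COc1cc(OCc2ccccc2)cc([C@@H]2c3cc(OC(=O)[C@@]56CC[C@@](C)(C(=O)O5)C6(C)C)c(OCc4ccccc4)cc3O[C@H]2c2ccc(OCc3ccccc3)cc2OCc2ccccc2)c1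
F3 | step 3 | (1S,4R)-camphanate of the (2S,3S) enantiomer of 5 | c1ccccc1COc1cc(OCc2ccccc2)cc([C@H]2c3cc(OC(=O)[C@@]56CC[C@@](C)(C(=O)O5)C6(C)C)c(OCc4ccccc4)cc3O[C@@H]2c2ccc(OCc3ccccc3)cc2OCc2ccccc2)c1
F4 | step 9 | racemic [3,5-bis(benzyloxy)phenyl](4-bromo-2,6-difluorophenyl)methanol | OC(c1c(F)cc(Br)cc1F)c1cc(OCc2ccccc2)cc(OCc2ccccc2)c1
F5 | step 9 | [3,5-bis(benzyloxy)phenyl](4-bromo-2,6-difluorophenyl)methanone | O=C(c1c(F)cc(Br)cc1F)c1cc(OCc2ccccc2)cc(OCc2ccccc2)c1
F6 | step 9 | [2-(benzyloxy)-4-bromo-6-fluorophenyl][3,5-bis(benzyloxy)phenyl]methanone | O=C(c1c(F)cc(Br)cc1OCc1ccccc1)c1cc(OCc2ccccc2)cc(OCc2ccccc2)c1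
F7 | step 9 | [2-(benzyloxy)-4-bromo-6-(DBF-5-ylmethoxy)phenyl][3,5-bis(benzyloxy)phenyl]methanone | c1ccccc1COc1cc(OCc2ccccc2)cc([C@@H]2c3cc(COc4cc(Br)cc(OCc5ccccc5)c4C(=O)c4cc(OCc5ccccc5)cc(OCc5ccccc5)c4)c(OCc4ccccc4)cc3O[C@H]2c2ccc(OCc3ccccc3)cc2OCc2ccccc2)c1
F8 | step 14 | octaphenol bromide (18 with all eight benzyl groups replaced by H) | Oc1cc(O)cc([C@@H]2c3cc([C@@H]4Oc5cc(Br)cc(O)c5[C@H]4c4cc(O)cc(O)c4)c(O)cc3O[C@H]2c2ccc(O)cc2O)c1
F9 | step 14 | octakis-O-(tert-butyldimethylsilyl) ether of F8 | CC(C)(C)[Si](C)(C)Oc1cc(O[Si](C)(C)C(C)(C)C)cc([C@@H]2c3cc([C@@H]4Oc5cc(Br)cc(O[Si](C)(C)C(C)(C)C)c5[C@H]4c4cc(O[Si](C)(C)C(C)(C)C)cc(O[Si](C)(C)C(C)(C)C)c4)c(O[Si](C)(C)C(C)(C)C)cc3O[C@H]2c2ccc(O[Si](C)(C)C(C)(C)C)cc2O[Si](C)(C)C(C)(C)C)c1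
F10 | step 14 | 2,4-bis(tert-butyldimethylsilyloxy)benzaldehyde | O=Cc1ccc(O[Si](C)(C)C(C)(C)C)cc1O[Si](C)(C)C(C)(C)C
F11 | step 14 | 2,4-bis(tert-butyldimethylsilyloxy)styrene | C=Cc1ccc(O[Si](C)(C)C(C)(C)C)cc1O[Si](C)(C)C(C)(C)C
F12 | step 14 | decakis-O-(tert-butyldimethylsilyl) derivative of the target | CC(C)(C)[Si](C)(C)Oc1cc(O[Si](C)(C)C(C)(C)C)cc([C@@H]2c3cc([C@@H]4Oc5cc(/C=C/c6ccc(O[Si](C)(C)C(C)(C)C)cc6O[Si](C)(C)C(C)(C)C)cc(O[Si](C)(C)C(C)(C)C)c5[C@H]4c4cc(O[Si](C)(C)C(C)(C)C)cc(O[Si](C)(C)C(C)(C)C)c4)c(O[Si](C)(C)C(C)(C)C)cc3O[C@H]2c2ccc(O[Si](C)(C)C(C)(C)C)cc2O[Si](C)(C)C(C)(C)C)c1
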